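**Retrosynthetic overview**

- Target 13 is the (1Z,2S,3S)-1-benzylidene-2,3-diarylindane-4,6-diol (C1 = benzylidene carbon, C2 bears the 3,5-dihydroxyphenyl group, C3 the 4-hydroxyphenyl group, C3a and C7a are the ring A fusion carbons). The strategy rests on one feature: ring A is oxygenated only at C4 and C6, so C7a, the aromatic carbon bonded to C1, is meta to both oxygens and out of Friedel–Crafts reach. The chain C7a–C3a–C3–C2–C1 nevertheless coincides with C8a–C4a–C4–C3–C2 of 5,7-dimethoxycoumarin, whose ring oxygen on C8a can be made a triflate, and the exocyclic aryl lies cis to C7a, where a syn carbopalladation leaves the metal.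
- Disconnections, last first: the six O–CH3 bonds; then, in one operation, the aryl–CH bond (Suzuki coupling) and the C7a–C1 bond (5-exo-dig carbopalladation of a terminal alkyne by the aryl triflate).
- The alkyne is the homologated lactone carbonyl and the triflate the freed lactone oxygen of a trans-3,4-diaryl-5,7-dimethoxychroman-2-one. That lactone comes from α-arylation (C2 aryl) of the product of an asymmetric rhodium-catalysed 1,4-addition (C3 aryl) to the coumarin.
- Ring order: the lactone ring arrives with the coumarin, carries both stereocentres and is opened in step 4; the five-membered carbocycle is the only ring built and is closed in step 6.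

Key step: step 6

Assumption: the sense of induction in step 1 is taken to follow that of unsubstituted coumarins ((S)-ligand to (S)-lactone; the methoxy groups do not change the CIP ranking at C4). If the first batch proves antipodal, (R)-Segphos is used and nothing else changes.

**Route**

Step 1
Reactants: 1 5,7-dimethoxycoumarin; 2 4-methoxyphenylboronic acid
Product: 3 (S)-5,7-dimethoxy-4-(4-methoxyphenyl)chroman-2-one
Conditions: Rh(acac)(C2H4)2 (3 mol %), (S)-Segphos (3.3 mol %), 2 (5 equiv, in portions), dioxane/H2O 10:1, 60 °C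
Reagents that add atoms: none
Why: Hayashi–Miyaura reaction (asymmetric 1,4-addition of an arylboronic acid under monovalent rhodium): the aryl–rhodium species inserts the coumarin C3=C4 bond on the face chosen by the C2-symmetric bisphosphine and water protonates the rhodium enolate, so the C4 stereocentre is set by the ligand; the large excess of 2 offsets protodeboronation and the lower electrophilicity of this electron-rich coumarin.

Step 2
Reactants: 3 (S)-5,7-dimethoxy-4-(4-methoxyphenyl)chroman-2-one; 4 1-bromo-3,5-dimethoxybenzene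
Product: 7 (3S,4S)-3-(3,5-dimethoxyphenyl)-5,7-dimethoxy-4-(4-methoxyphenyl)chroman-2-one (trans), via lithium enolate 5 (not isolated), via chlorozinc enolate 6 (not isolated)
Conditions: LiN(SiMe3)2 (1.1 equiv), THF, −78 °C; ZnCl2 (1.2 equiv), −78 °C to rt; 4, Pd(dba)2 (5 mol %), P(t-Bu)3 (5 mol %), THF, rt to 50 °C; then DBU (0.1 equiv), CH2Cl2, rt
Reagents that add atoms: none
Why: Palladium-catalysed α-arylation of an ester enolate in its Negishi-type form: the zinc enolate is used in place of the lithium enolate because it should neither expel the aryloxide to a ketene nor deprotonate the product, the aryl is delivered to C3 on the face opposite the C4 aryl, and trans is also the thermodynamic arrangement, which the DBU treatment secures through the enolisable C3–H while C4 is not acidic.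

Step 3
Reactants: 7 (3S,4S)-3-(3,5-dimethoxyphenyl)-5,7-dimethoxy-4-(4-methoxyphenyl)chroman-2-one
Product: 8 (3S,4S)-3-(3,5-dimethoxyphenyl)-5,7-dimethoxy-4-(4-methoxyphenyl)chroman-2-ol (lactol, both anomers)
Conditions: (i-Bu)2AlH (1.2 equiv), CH2Cl2, −78 °C; aq. potassium sodium tartrate
Reagents that add atoms: none
Why: Partial hydride reduction of a lactone, which at −78 °C should stop at the hemiacetal oxidation level; the new anomeric centre is of no consequence because that carbon becomes an alkyne carbon, and C3 and C4 are untouched.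

Step 4
Reactants: 8 (3S,4S)-3-(3,5-dimethoxyphenyl)-5,7-dimethoxy-4-(4-methoxyphenyl)chroman-2-ol
Product: 10 2-[(1S,2R)-2-(3,5-dimethoxyphenyl)-1-(4-methoxyphenyl)but-3-yn-1-yl]-3,5-dimethoxyphenol, via hydroxy aldehyde 9 (not isolated)
Conditions: dimethyl (1-diazo-2-oxopropyl)phosphonate (2 equiv), K2CO3 (3 equiv), MeOH/THF, 0 °C to rt, short reaction time; aq. NH4Cl
Reagents that add atoms: dimethyl (1-diazo-2-oxopropyl)phosphonate, CC(=O)C(=[N+]=[N-])P(=O)(OC)OC
Why: Ohira–Bestmann variant of the Seyferth–Gilbert homologation: the aryl hemiacetal opens readily to the phenoxide aldehyde, the diazomethylphosphonate anion made in the flask adds and eliminates phosphate, and loss of N2 with 1,2-hydrogen shift gives the terminal alkyne and the free phenol; both centres are retained if addition outruns enolisation of the α-aryl aldehyde (the descriptor at the propargylic carbon changes only through CIP ranking), and any epimer there is a diastereomer removable by chromatography.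

Step 5
Reactants: 10 2-[(1S,2R)-2-(3,5-dimethoxyphenyl)-1-(4-methoxyphenyl)but-3-yn-1-yl]-3,5-dimethoxyphenol
Product: 11 2-[(1S,2R)-2-(3,5-dimethoxyphenyl)-1-(4-methoxyphenyl)but-3-yn-1-yl]-3,5-dimethoxyphenyl trifluoromethanesulfonate
Conditions: Tf2O (1.2 equiv), pyridine (3 equiv), CH2Cl2, −20 to 0 °C
Reagents that add atoms: trifluoromethanesulfonic anhydride, FC(F)(F)S(=O)(=O)OS(=O)(=O)C(F)(F)F
Why: O-sulfonylation of a phenol, which turns the former lactone oxygen on the future C7a into a leaving group; the alkyne, the methyl ethers and the two non-acidic stereocentres should be inert.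

Step 6
Reactants: 11 2-[(1S,2R)-2-(3,5-dimethoxyphenyl)-1-(4-methoxyphenyl)but-3-yn-1-yl]-3,5-dimethoxyphenyl trifluoromethanesulfonate; 2 4-methoxyphenylboronic acid
Product: 12 (1Z,2S,3S)-2-(3,5-dimethoxyphenyl)-4,6-dimethoxy-3-(4-methoxyphenyl)-1-[(4-methoxyphenyl)methylidene]-2,3-dihydro-1H-indene (hexamethyl ether of the target)
Conditions: Pd(OAc)2 (5 mol %), SPhos (10 mol %), anhydrous K3PO4 (3 equiv), dioxane, 80 °C, no copper; 2 (1.5 equiv) added by syringe pump
Reagents that add atoms: none
Why: Zerovalent palladium carrying SPhos inserts into the C–OTf bond at the future C7a, and the aryl–palladium bond then adds syn across the tethered terminal alkyne, joining C7a to the internal alkyne carbon (C1) and leaving divalent palladium on the terminal carbon, cis to C7a and with no β-hydrogen. Transmetalation from the boronate of 2 and reductive elimination with retention put the 4-methoxyphenyl group where the metal stood. The closest known reaction type is the cyclisation–anion capture cascade, an intramolecular alkyne carbopalladation ended by Suzuki coupling, known for aryl halides and sulfonates bearing terminal or internal alkynes. The one ring closed is the five-membered carbocycle of the indane, by 5-exo-dig closure, the only mode open to the three-atom tether C3a–C3–C2 because a 6-endo syn addition cannot be accommodated in the ring. No new stereocentre is made; the new stereo-element, the Z alkene, follows from syn carbopalladation and coupling with retention, and C2 and C3 are not acidic enough to suffer under phosphate. The step needs insertion to come before both transmetalation and palladation of the alkynyl C–H, which the short tether (fast intramolecular insertion), the absence of copper, the weak anhydrous base and the slow addition of 2 should secure.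

Step 7
Reactants: 12 (1Z,2S,3S)-2-(3,5-dimethoxyphenyl)-4,6-dimethoxy-3-(4-methoxyphenyl)-1-[(4-methoxyphenyl)methylidene]-2,3-dihydro-1H-indene
Product: 13 (1Z,2S,3S)-2-(3,5-dihydroxyphenyl)-3-(4-hydroxyphenyl)-1-[(4-hydroxyphenyl)methylidene]-2,3-dihydro-1H-indene-4,6-diol (CNP0253309.1)
Conditions: BBr3 (12 equiv), CH2Cl2, −78 to 0 °C, dim light; poured into ice-cold aq. NaHCO3
Reagents that add atoms: none
Why: Sixfold Lewis acid demethylation of aryl methyl ethers (bromide attack on each boron-activated O–CH3, hydrolysis on quench), a standard last step for permethylated stilbenoid oligomers; the benzylic stereocentres are untouched, and low temperature, exclusion of light and a buffered cold quench should keep the Z alkene from isomerising or moving into the ring.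

**Compound list**

1 | 5,7-dimethoxycoumarin | O=C1C=Cc2c(OC)cc(OC)cc2O1 | starting material
2 | 4-methoxyphenylboronic acid | COc1ccc(B(O)O)cc1 | starting material
3 | (S)-5,7-dimethoxy-4-(4-methoxyphenyl)chroman-2-one | O=C1Oc2cc(OC)cc(OC)c2[C@H](c2ccc(OC)cc2)C1 | intermediate
4 | 1-bromo-3,5-dimethoxybenzene | COc1cc(Br)cc(OC)c1 | starting material
5 | lithium enolate of 3 (lithium (S)-5,7-dimethoxy-4-(4-methoxyphenyl)-4H-chromen-2-olate) | [Li]OC1=C[C@@H](c2ccc(OC)cc2)c2c(OC)cc(OC)cc2O1 | intermediate (not isolated)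
6 | chlorozinc enolate of 3 | Cl[Zn]OC1=C[C@@H](c2ccc(OC)cc2)c2c(OC)cc(OC)cc2O1 | intermediate (not isolated)
7 | (3S,4S)-3-(3,5-dimethoxyphenyl)-5,7-dimethoxy-4-(4-methoxyphenyl)chroman-2-one (trans) | O=C1Oc2cc(OC)cc(OC)c2[C@H](c2ccc(OC)cc2)[C@H]1c1cc(OC)cc(OC)c1 | intermediate
8 | (3S,4S)-3-(3,5-dimethoxyphenyl)-5,7-dimethoxy-4-(4-methoxyphenyl)chroman-2-ol (anomer mixture at C2) | OC1Oc2cc(OC)cc(OC)c2[C@H](c2ccc(OC)cc2)[C@H]1c1cc(OC)cc(OC)c1 | intermediate
9 | (2S,3S)-2-(3,5-dimethoxyphenyl)-3-(2-hydroxy-4,6-dimethoxyphenyl)-3-(4-methoxyphenyl)propanal | Oc1cc(OC)cc(OC)c1[C@H](c1ccc(OC)cc1)[C@H](C=O)c1cc(OC)cc(OC)c1 | intermediate (not isolated)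
10 | 2-[(1S,2R)-2-(3,5-dimethoxyphenyl)-1-(4-methoxyphenyl)but-3-yn-1-yl]-3,5-dimethoxyphenol | Oc1cc(OC)cc(OC)c1[C@H](c1ccc(OC)cc1)[C@H](C#C)c1cc(OC)cc(OC)c1 | intermediate
11 | 2-[(1S,2R)-2-(3,5-dimethoxyphenyl)-1-(4-methoxyphenyl)but-3-yn-1-yl]-3,5-dimethoxyphenyl trifluoromethanesulfonate | FC(F)(F)S(=O)(=O)Oc1cc(OC)cc(OC)c1[C@H](c1ccc(OC)cc1)[C@H](C#C)c1cc(OC)cc(OC)c1 | intermediate
12 | (1Z,2S,3S)-2-(3,5-dimethoxyphenyl)-4,6-dimethoxy-3-(4-methoxyphenyl)-1-[(4-methoxyphenyl)methylidene]-2,3-dihydro-1H-indene | COc1ccc(/C=C2\c3cc(OC)cc(OC)c3[C@H](c3ccc(OC)cc3)[C@H]2c2cc(OC)cc(OC)c2)cc1 | intermediate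
13 | (1Z,2S,3S)-2-(3,5-dihydroxyphenyl)-3-(4-hydroxyphenyl)-1-[(4-hydroxyphenyl)methylidene]-2,3-dihydro-1H-indene-4,6-diol | Oc1ccc(/C=C2\c3cc(O)cc(O)c3[C@H](c3ccc(O)cc3)[C@H]2c2cc(O)cc(O)c2)cc1 | target

**Step count and risks**

Total step count: 7. Longest linear sequence: 7 steps (1 to 13).

Steps most likely to fail:

Step 2. The enolate may expel the aryloxide (ketene formation, self-acylation), or the coupling may stall at the hindered α-carbon next to the C4 aryl. The fallback sets out from lactone 3 and moves the arylation to an open-chain alkyl ester, whose enolate has no aryloxide to lose.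
- NaOMe in MeOH opens 3, and BnBr in DMF caps the phenoxide, giving methyl (3S)-3-[2-(benzyloxy)-4,6-dimethoxyphenyl]-3-(4-methoxyphenyl)propanoate F1.
- F1 is α-arylated with bromide 4 (LiNCy2, Pd(dba)2, P(t-Bu)3, toluene, rt) to methyl (3S)-3-[2-(benzyloxy)-4,6-dimethoxyphenyl]-2-(3,5-dimethoxyphenyl)-3-(4-methoxyphenyl)propanoate F2, taken on as both C2 epimers.
- H2 over Pd/C in EtOAc frees the phenol, giving methyl (3S)-2-(3,5-dimethoxyphenyl)-3-(2-hydroxy-4,6-dimethoxyphenyl)-3-(4-methoxyphenyl)propanoate F3.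
- p-TsOH in hot toluene closes the lactone with loss of methanol. Whatever (3R,4S)-3-(3,5-dimethoxyphenyl)-5,7-dimethoxy-4-(4-methoxyphenyl)chroman-2-one F4 (the cis epimer) forms is converged by DBU on the trans-lactone 7, where the route is rejoined.

Step 4. The transient α-aryl aldehyde may enolise under carbonate in methanol (epimerisation at the carbon that becomes C2), or the lactol may open too slowly for a short, cold reaction. The fallback sets out from lactol 8 and avoids a basic aldehyde stage.
- Ramirez olefination with preformed Ph3P=CBr2 (CBr4, PPh3, Zn, CH2Cl2, 0 °C to rt, excess reagent because of the free phenol) should give 2-[(1S,2R)-4,4-dibromo-2-(3,5-dimethoxyphenyl)-1-(4-methoxyphenyl)but-3-en-1-yl]-3,5-dimethoxyphenol F5.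
- n-BuLi (3 equiv, THF, −78 °C, then aq. NH4Cl) completes the Corey–Fuchs sequence through bromine–lithium exchange and Fritsch–Buttenberg–Wiechell rearrangement, returning to the alkyne phenol 10.

Step 6. The aryl–palladium species may be captured by the boronate before the alkyne inserts, the alkynyl C–H may be palladated or oligomerised, or the alkenyl–palladium may lose its geometry. The fallback sets out from alkyne phenol 10 and forms the same C7a–C1 bond by a Heck reaction on a preformed Z alkene.
- Sonogashira coupling with 4-iodoanisole (Pd(PPh3)2Cl2, CuI, Et3N) gives 2-[(1S,2S)-2-(3,5-dimethoxyphenyl)-1,4-bis(4-methoxyphenyl)but-3-yn-1-yl]-3,5-dimethoxyphenol F6.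
- Semi-hydrogenation (H2, Pd/CaCO3 poisoned with Pb(OAc)2, quinoline) gives 2-[(1S,2S,3Z)-2-(3,5-dimethoxyphenyl)-1,4-bis(4-methoxyphenyl)but-3-en-1-yl]-3,5-dimethoxyphenol F7.
- Tf2O and pyridine give 2-[(1S,2S,3Z)-2-(3,5-dimethoxyphenyl)-1,4-bis(4-methoxyphenyl)but-3-en-1-yl]-3,5-dimethoxyphenyl trifluoromethanesulfonate F8.
- Intramolecular Heck cyclisation of F8 (Pd(OAc)2, PPh3, 1,2,2,6,6-pentamethylpiperidine, MeCN, 80 °C) proceeds by 5-exo-trig syn insertion and syn elimination of the only β-hydrogen, on C1. This sequence carries the Z alkene over into the exocyclic alkene with the anisyl group cis to C7a, giving hexamethyl ether 12.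

Further compounds
F1 | step 2 | methyl (3S)-3-[2-(benzyloxy)-4,6-dimethoxyphenyl]-3-(4-methoxyphenyl)propanoate | O(Cc1ccccc1)c1cc(OC)cc(OC)c1[C@H](c1ccc(OC)cc1)CC(=O)OC
F2 | step 2 | methyl (3S)-3-[2-(benzyloxy)-4,6-dimethoxyphenyl]-2-(3,5-dimethoxyphenyl)-3-(4-methoxyphenyl)propanoate (both C2 epimers) | O(Cc1ccccc1)c1cc(OC)cc(OC)c1[C@H](c1ccc(OC)cc1)C(c1cc(OC)cc(OC)c1)C(=O)OC
F3 | step 2 | methyl (3S)-2-(3,5-dimethoxyphenyl)-3-(2-hydroxy-4,6-dimethoxyphenyl)-3-(4-methoxyphenyl)propanoate (both C2 epimers) | Oc1cc(OC)cc(OC)c1[C@H](c1ccc(OC)cc1)C(c1cc(OC)cc(OC)c1)C(=O)OC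
F4 | step 2 | (3R,4S)-3-(3,5-dimethoxyphenyl)-5,7-dimethoxy-4-(4-methoxyphenyl)chroman-2-one (cis epimer) | O=C1Oc2cc(OC)cc(OC)c2[C@H](c2ccc(OC)cc2)[C@@H]1c1cc(OC)cc(OC)c1
F5 | step 4 | 2-[(1S,2R)-4,4-dibromo-2-(3,5-dimethoxyphenyl)-1-(4-methoxyphenyl)but-3-en-1-yl]-3,5-dimethoxyphenol | Oc1cc(OC)cc(OC)c1[C@H](c1ccc(OC)cc1)[C@H](C=C(Br)Br)c1cc(OC)cc(OC)c1
F6 | step 6 | 2-[(1S,2S)-2-(3,5-dimethoxyphenyl)-1,4-bis(4-methoxyphenyl)but-3-yn-1-yl]-3,5-dimethoxyphenol | Oc1cc(OC)cc(OC)c1[C@H](c1ccc(OC)cc1)[C@H](C#Cc1ccc(OC)cc1)c1cc(OC)cc(OC)c1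
F7 | step 6 | 2-[(1S,2S,3Z)-2-(3,5-dimethoxyphenyl)-1,4-bis(4-methoxyphenyl)but-3-en-1-yl]-3,5-dimethoxyphenol | Oc1cc(OC)cc(OC)c1[C@H](c1ccc(OC)cc1)[C@H](/C=C\c1ccc(OC)cc1)c1cc(OC)cc(OC)c1
F8 | step 6 | 2-[(1S,2S,3Z)-2-(3,5-dimethoxyphenyl)-1,4-bis(4-methoxyphenyl)but-3-en-1-yl]-3,5-dimethoxyphenyl trifluoromethanesulfonate | FC(F)(F)S(=O)(=O)Oc1cc(OC)cc(OC)c1[C@H](c1ccc(OC)cc1)[C@H](/C=C\c1ccc(OC)cc1)c1cc(OC)cc(OC)c1
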